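## Retrosynthetic overview

1. C6–geranyl bond, made last: formal [1,3] O→C shift of a 5‑O‑geranyl ether. The 5‑O tether delivers geranyl to C6 rather than C8 and releases the 5‑OH.
2. C2–phenyl bond, which sets the only stereocentre: Rh‑catalysed enantioselective 1,4‑addition of PhB(OH)2 to a chromone. The geranyl ether also serves as the 5‑OH protecting group in this step.
3. 5‑O–geranyl and 7‑O–Me bonds: two sequential, pKa‑differentiated O‑alkylations of 5,7‑dihydroxychromone.
4. Rings: A and C are bought fused as the chromone and B is bought as the boronic acid. No ring is formed in the route; ring C is only converted from pyranone to dihydropyranone when C2 becomes sp3.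

Assumptions:
- Natural (S)‑pinostrobin and (S)‑pinocembrin are deliberately not used as starting materials, so C2 is set by the route.
- "Single enantiomer" is taken as ≥95% ee by chiral HPLC.
- The geranyl bromide used is ≥95% E.

## Route

**Step 1**
Reactants: 1, 5,7‑dihydroxychromone (5,7‑dihydroxy‑4H‑chromen‑4‑one); 2, iodomethane
Product: 3, 5‑hydroxy‑7‑methoxychromone
Conditions: MeI (1.05 equiv), K2CO3 (1.1 equiv), acetone, reflux
Reagents that add atoms: iodomethane, CI
Why: Chemoselective Williamson etherification, because the 7‑OH is a free vinylogous acid and is alkylated first while the 5‑OH is hydrogen‑bonded to C4=O and stays untouched with one equivalent of MeI.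

**Step 2**
Reactants: 3, 5‑hydroxy‑7‑methoxychromone; 4, geranyl bromide ((2E)‑1‑bromo‑3,7‑dimethylocta‑2,6‑diene)
Product: 5, 5‑[(2E)‑3,7‑dimethylocta‑2,6‑dienyloxy]‑7‑methoxychromone
Conditions: geranyl bromide (1.4 equiv), dry K2CO3 (3 equiv), cat. TBAI, DMF, 50–60 °C
Reagents that add atoms: geranyl bromide, BrC/C=C(\C)CCC=C(C)C
Why: Williamson SN2 O‑alkylation in a dipolar aprotic solvent forces the chelated phenoxide to react at oxygen at the primary allylic carbon, retaining the E‑alkene, and the achiral chromone tolerates anhydrous carbonate.

**Step 3**
Reactants: 5, 5‑geranyloxy‑7‑methoxychromone; 6, phenylboronic acid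
Product: 7, (2S)‑5‑geranyloxy‑7‑methoxyflavanone ((2S)‑2‑phenylchroman‑4‑one core)
Conditions: [RhCl(C2H4)2]2 (1.5 mol %), (S)‑MeO‑F12‑BIPHEP (3.3 mol %), aq KOH (10 mol %), PhB(OH)2 (3 equiv), toluene/H2O 10:1, 25 °C (up to 40 °C if slow), Ar
Reagents that add atoms: phenylboronic acid, OB(O)c1ccccc1 (delivers C6H5; the C3‑H comes from water)
Why: Hayashi–Miyaura asymmetric conjugate addition in which the (S)‑biaryl diphosphine–Rh–Ph species should add to the same enone face that gives (S)‑3‑phenylcyclohexanone, which maps onto (2S) here (check by CD and use the (R)‑ligand if it reads 2R), while the electron‑poor ligand permits room‑temperature, near‑neutral conditions, the masked 5‑OH cannot sequester Rh as an acac‑type O,O‑chelate, and the trisubstituted alkenes are inert to Rh–Ar.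

**Step 4**
Reactants: 7, (2S)‑5‑geranyloxy‑7‑methoxyflavanone
Product: 8, (2S)‑6‑geranylpinostrobin (target)
Conditions: montmorillonite K10 (about 2 wt equiv, dried), CH2Cl2, 0 °C, 1–3 h; filter; chromatography to remove the 8‑geranyl isomer and pinostrobin
Reagents that add atoms: none
Why: Clay‑promoted formal [1,3]‑sigmatropic O→C rearrangement of an ortho‑acyl aryl allyl ether (tight‑ion‑pair, intramolecular Friedel–Crafts allylation) bonds the primary geranyl terminus to the adjacent C6 with E geometry retained, and these cold, base‑free conditions avoid the retro‑oxa‑Michael opening that would racemise C2, so the (2S) centre is carried through.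

## Compound list

| No. | Name | SMILES | Role |
|---|---|---|---|
| 1 | 5,7‑dihydroxychromone | O=c1ccoc2cc(O)cc(O)c12 | starting material |
| 2 | iodomethane | CI | starting material |
| 3 | 5‑hydroxy‑7‑methoxychromone | COc1cc(O)c2c(=O)ccoc2c1 | intermediate |
| 4 | geranyl bromide (E) | BrC/C=C(\C)CCC=C(C)C | starting material |
| 5 | 5‑(E)‑geranyloxy‑7‑methoxychromone | COc1cc(OC/C=C(\C)CCC=C(C)C)c2c(=O)ccoc2c1 | intermediate |
| 6 | phenylboronic acid | OB(O)c1ccccc1 | starting material |
| 7 | (2S)‑5‑(E)‑geranyloxy‑7‑methoxyflavanone | COc1cc2c(c(OC/C=C(\C)CCC=C(C)C)c1)C(=O)C[C@@H](c1ccccc1)O2 | intermediate |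
| 8 | (2S)‑6‑geranylpinostrobin | COc1cc2c(c(O)c1C/C=C(\C)CCC=C(C)C)C(=O)C[C@@H](c1ccccc1)O2 | target |

## Summary

Total step count: 4
Longest linear sequence: 4

Steps most likely to fail, each with a fallback that changes the approach:

1. **Step 4 (O→C geranyl shift).**
   - Risks: competing C8 migration, loss of geranyl to give (S)‑pinostrobin, and acid cyclisation of the product to a chroman.
   - Fallback: replace the migration with cross‑coupling. Take (S)‑pinostrobin (the de‑geranylated by‑product, or made by running step 3 on a 5‑O‑MOM chromone followed by mild acid). Iodinate at C6 ortho to the free 5‑OH with BnMe3N·ICl2 and CaCO3 in CH2Cl2/MeOH. Then run a Stille coupling with (E)‑geranyl‑SnBu3 using Pd(PPh3)4 in DMF. All of these conditions are non‑basic, so C2 is safe.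

2. **Step 3 (Rh 1,4‑addition).**
   - Risks: low conversion on an electron‑rich, peri‑substituted chromone, β‑aryloxide elimination to the chalcone, and eroded ee.
   - Fallback: set C2 by substitution instead of conjugate addition.
     - Make 2'‑hydroxy‑6'‑geranyloxy‑4'‑methoxyacetophenone by mono‑geranylation of 2',6'‑dihydroxy‑4'‑methoxyacetophenone.
     - Carry out an enantioselective acetate aldol with PhCHO to give the (R)‑β‑hydroxy ketone.
     - Close the O1–C2 bond by intramolecular Mitsunobu reaction with inversion, which gives 7.

3. **Step 2 (alkylation of the chelated 5‑OH).**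
   - Risks: sluggish reaction, C‑alkylation or SN2' products, and pyranone opening by adventitious hydroxide.
   - Fallback: install the ether before ring C exists. Mono‑O‑geranylate 2',6'‑dihydroxy‑4'‑methoxyacetophenone, condense it with DMF‑DMA to the enaminone, and close the remaining 2'‑OH onto it under mild acid (AcOH or silica) to give 5. In this variant ring C is formed after the etherification.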